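**Retrosynthetic overview**
1. Target 19 ⇐ 2‑methoxy quinone 18 ⇐ Diels–Alder/dehydrogenation of trienoic acid 16 (carried as its SO2 adduct 13) with quinone 15; the benzenoid ring of the naphthoquinone is formed last.
2. 13 ⇐ diol 8 by excision of the secondary oxygen (cyclic thionocarbonate) and CH2OH → CO2H.
3. 8 ⇐ epoxy alcohol 5: rings A and B of the decalin close together in one epoxide‑triggered radical bicyclisation; the epoxide C–O stereocentre fixes the absolute configuration.
4. Key bonds: the two C–O bonds of 5 (the allylic C–OH, which ends as a carboxyl oxygen of the target, and the chiral epoxide), installed in one flask on racemic polyene 3.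
5. 3 ⇐ 3‑methyl‑3‑sulfolene 1 + (2E,6E)‑farnesyl bromide 2; 15 ⇐ phenol 14.

Assumption: decalin locants are used for the terpenoid part (C‑1 bears the carboxyl carbon; ring fusion C‑4a/C‑8a; C‑5 bears the side chain); compounds 3–13 are mixtures of both epimers at the sulfolene ring C‑2, a centre destroyed in step 8; (2E,6E)‑farnesyl bromide and D‑(−)‑diethyl tartrate are bought.

Step 1
Reactants: 1 3‑methyl‑2,5‑dihydrothiophene 1,1‑dioxide; 2 (2E,6E)‑farnesyl bromide
Product: 3 3‑methyl‑2‑[(2E,6E)‑farnesyl]‑2,5‑dihydrothiophene 1,1‑dioxide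
Conditions: LiN(SiMe3)2 (1.1 equiv) added to 1 + 2, THF–HMPA, −78 °C
Reagents that add atoms: none
Why: Alkylation of a sulfone‑stabilised allylic carbanion (SN2 at the primary allylic bromide, the unstable anion being trapped as it forms) occurs at ring C‑2 next to the methyl‑bearing carbon, leaves the (2E,6E) geometry untouched, and creates only a ring stereocentre that is lost in step 8.

Step 2
Reactants: 3 3‑methyl‑2‑[(2E,6E)‑farnesyl]‑2,5‑dihydrothiophene 1,1‑dioxide
Product: 5 (10R,11R)‑10,11‑epoxy‑12‑hydroxyfarnesyl sulfolene, via allylic alcohol 4 (not isolated)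
Conditions: SeO2 (5 mol%), Ti(OiPr)4 (10 mol%), D‑(−)‑diethyl tartrate (12 mol%), tBuOOH (2.5 equiv, anhydrous), 4 Å MS, CH2Cl2, 0 °C
Reagents that add atoms: tert‑butyl hydroperoxide, CC(C)(C)OO
Why: Proposed new method: selenium/titanium relay catalysis in one flask, in which catalytic SeO2/tBuOOH performs the ene/[2,3]‑sigmatropic oxygenation of the most electron‑rich, least hindered terminal trisubstituted alkene at its (E)‑methyl group, the nascent (E)‑allylic selenite ester/alcohol 4 exchanges onto the Ti(OiPr)4–D‑(−)‑tartrate complex and is epoxidised there by the same hydroperoxide on the face giving the (10R,11R)‑epoxide (opposite to the L‑(+)‑tartrate outcome), and the epoxy alcohol, no longer a selenium substrate, escapes over‑oxidation to the enal; the closest known reaction types are the Sharpless–Umbreit SeO2/tBuOOH allylic hydroxylation and the Katsuki–Sharpless asymmetric epoxidation, not yet run as a coupled catalytic pair.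

Step 3
Reactants: 5 (10R,11R)‑10,11‑epoxy‑12‑hydroxyfarnesyl sulfolene
Product: 8 bicyclic sulfolene diol (1S,2R,4aS,5R,8aS), via epoxy silyl ether 6 (not isolated), via bis‑silyl ether 7 (not isolated)
Conditions: Me3SiCl, 2,4,6‑collidine, Cp2TiCl2 (0.2 equiv), Mn, THF, rt; then 0.5 M HCl
Reagents that add atoms: none
Why: Titanocene‑mediated reductive epoxide opening and 6‑endo/6‑endo radical bicyclisation (Cp2TiCl, trivalent titanium, turned over by Mn/Me3SiCl/collidine): the tertiary radical closes rings A and B through a chair–chair transition state with the retained (R)‑C–O bond equatorial, which sets C‑4a(S) and C‑8a(S) (trans‑decalin) and C‑5(R) (side chain equatorial), while the planar radical carbon becomes C‑1(S) with the larger CH2OSiMe3 arm pseudo‑equatorial and CH3 axial (selectivity expected to be only moderate; the C‑1 epimer is removed by chromatography), and the final tertiary radical is trapped by a second Cp2TiCl and loses a methyl β‑hydrogen to give the exocyclic alkene.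

Step 4
Reactants: 8 bicyclic sulfolene diol (1S,2R,4aS,5R,8aS)
Product: 9 cyclic thionocarbonate of diol 8
Conditions: 1,1′‑thiocarbonyldiimidazole, DMAP (cat.), THF, 50 °C
Reagents that add atoms: 1,1′‑thiocarbonyldiimidazole, S=C(n1ccnc1)n1ccnc1
Why: Thiocarbonylation of the trans‑diequatorial 1,3‑diol closes a six‑membered 1,3‑dioxane‑2‑thione without touching a stereocentre.

Step 5
Reactants: 9 cyclic thionocarbonate of diol 8
Product: 11 bicyclic sulfolene primary alcohol (1S,4aS,5R,8aS), via S‑stannyl thiocarbonate 10 (not isolated)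
Conditions: Bu3SnH, Et3B (cat.)/air, toluene, rt; then wet silica gel
Reagents that add atoms: none
Why: Barton‑type radical deoxygenation of a cyclic thionocarbonate, in which the tin radical adds to C=S and the ring fragments towards the more stable secondary C‑2 radical (not the primary CH2), which Bu3SnH reduces to CH2, the primary oxygen staying as thiocarbonate 10 that loses COS on hydrolytic work‑up.

Step 6
Reactants: 11 bicyclic sulfolene primary alcohol (1S,4aS,5R,8aS)
Product: 13 bicyclic sulfolene carboxylic acid (1S,4aS,5R,8aS), via aldehyde 12 (not isolated)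
Conditions: TEMPO (0.3 equiv), PhI(OAc)2 (2.5 equiv), MeCN–H2O (1:1), rt
Reagents that add atoms: water, O
Why: Oxoammonium (TEMPO/PhI(OAc)2) oxidation of the neopentyl alcohol through the aldehyde hydrate; the quaternary C‑1 cannot epimerise and the alkene and sulfone are inert.

Step 7
Reactants: 14 3‑methoxy‑2‑methylphenol
Product: 15 2‑methoxy‑3‑methyl‑1,4‑benzoquinone
Conditions: Co(salen) [Co(C16H14N2O2)] (5 mol%), O2 (1 atm), MeCN, rt
Reagents that add atoms: dioxygen, O=O
Why: Cobalt–salen‑catalysed aerobic oxidation of a phenol with a free para position gives the para‑quinone.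

Step 8
Reactants: 13 bicyclic sulfolene carboxylic acid (1S,4aS,5R,8aS); 15 2‑methoxy‑3‑methyl‑1,4‑benzoquinone
Product: 18 2‑methoxy naphthoquinone acid (1S,4aS,5R,8aS), via diene acid 16 (not isolated), via cycloadduct 17 (not isolated)
Conditions: 15 (3.3 equiv), toluene, 110 °C
Reagents that add atoms: none
Why: Cheletropic SO2 extrusion (disrotatory, giving only the (E)‑diene), Diels–Alder reaction and dehydrogenation by excess quinone: the CH2 terminus of the 1‑alkyl‑2‑methyl diene (larger HOMO coefficient) bonds to C‑5 of 15, the carbon β to the more electrophilic C‑1 carbonyl (C‑4 is a vinylogous ester carbonyl), so the terpenyl‑CH2 carbon ends peri to the carbonyl flanked by OCH3, and two further equivalents of 15 aromatise the adduct, erasing its transient stereocentres.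

Step 9
Reactants: 18 2‑methoxy naphthoquinone acid (1S,4aS,5R,8aS)
Product: 19 target hydroxynaphthoquinone acid (1S,4aS,5R,8aS)
Conditions: LiOH (1 M aq, 4 equiv), THF–MeOH, rt; then 1 M HCl
Reagents that add atoms: lithium hydroxide, [Li+].[OH-]
Why: Addition–elimination hydrolysis of the vinylogous methyl ester of the 2‑methoxy‑1,4‑naphthoquinone gives the hydroxyquinone anion and, after acidification, the target, with no stereocentre involved.

**Compound list**
1 | 3‑methyl‑2,5‑dihydrothiophene 1,1‑dioxide (3‑methyl‑3‑sulfolene) | CC1=CCS(=O)(=O)C1 | starting material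
2 | (2E,6E)‑1‑bromo‑3,7,11‑trimethyldodeca‑2,6,10‑triene ((2E,6E)‑farnesyl bromide) | CC(C)=CCC/C(C)=C/CC/C(C)=C/CBr | starting material
3 | 3‑methyl‑2‑[(2E,6E)‑3,7,11‑trimethyldodeca‑2,6,10‑trien‑1‑yl]‑2,5‑dihydrothiophene 1,1‑dioxide (racemic at ring C‑2) | CC(C)=CCC/C(C)=C/CC/C(C)=C/CC1C(C)=CCS1(=O)=O | intermediate
4 | 2‑[(2E,6E,10E)‑12‑hydroxy‑3,7,11‑trimethyldodeca‑2,6,10‑trien‑1‑yl]‑3‑methyl‑2,5‑dihydrothiophene 1,1‑dioxide (formed in situ) | OC/C(C)=C/CC/C(C)=C/CC/C(C)=C/CC1C(C)=CCS1(=O)=O | intermediate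
5 | 2‑[(2E,6E)‑9‑[(2R,3R)‑3‑(hydroxymethyl)‑3‑methyloxiran‑2‑yl]‑3,7‑dimethylnona‑2,6‑dien‑1‑yl]‑3‑methyl‑2,5‑dihydrothiophene 1,1‑dioxide | OC[C@@]1(C)O[C@@H]1CC/C(C)=C/CC/C(C)=C/CC2C(C)=CCS2(=O)=O | intermediate
6 | trimethylsilyl ether of 5 at the primary hydroxyl (formed in situ) | C[Si](C)(C)OC[C@@]1(C)O[C@@H]1CC/C(C)=C/CC/C(C)=C/CC2C(C)=CCS2(=O)=O | intermediate
7 | bis(trimethylsilyl) ether of diol 8 (formed in situ) | C=C1CC[C@H]2[C@@](C)(CC[C@@H](O[Si](C)(C)C)[C@]2(C)CO[Si](C)(C)C)[C@@H]1CC3C(C)=CCS3(=O)=O | intermediate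
8 | (1S,2R,4aS,5R,8aS)‑1‑(hydroxymethyl)‑1,4a‑dimethyl‑6‑methylidene‑5‑[(3‑methyl‑1,1‑dioxo‑2,5‑dihydrothiophen‑2‑yl)methyl]decahydronaphthalen‑2‑ol (2‑OH and 1‑CH2OH equatorial, 1‑CH3 axial, trans ring fusion) | C=C1CC[C@H]2[C@@](C)(CC[C@@H](O)[C@]2(C)CO)[C@@H]1CC3C(C)=CCS3(=O)=O | intermediate
9 | cyclic thionocarbonate (1,3‑dioxane‑2‑thione) bridging O‑2 and the 1‑CH2O of 8 | C=C1CC[C@H]2[C@@](C)(CC[C@H]3OC(=S)OC[C@@]32C)[C@@H]1CC4C(C)=CCS4(=O)=O | intermediate
10 | O‑{[(1S,4aS,5R,8aS)‑decalinyl]methyl} S‑(tributylstannyl) thiocarbonate of alcohol 11 (formed in situ) | C=C1CC[C@H]2[C@@](C)(CCC[C@]2(C)COC(=O)S[Sn](CCCC)(CCCC)CCCC)[C@@H]1CC3C(C)=CCS3(=O)=O | intermediate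
11 | [(1S,4aS,5R,8aS)‑1,4a‑dimethyl‑6‑methylidene‑5‑[(3‑methyl‑1,1‑dioxo‑2,5‑dihydrothiophen‑2‑yl)methyl]decahydronaphthalen‑1‑yl]methanol | C=C1CC[C@H]2[C@@](C)(CCC[C@]2(C)CO)[C@@H]1CC3C(C)=CCS3(=O)=O | intermediate
12 | (1S,4aS,5R,8aS)‑1,4a‑dimethyl‑6‑methylidene‑5‑[(3‑methyl‑1,1‑dioxo‑2,5‑dihydrothiophen‑2‑yl)methyl]decahydronaphthalene‑1‑carbaldehyde (formed in situ) | C=C1CC[C@H]2[C@@](C)(CCC[C@]2(C)C=O)[C@@H]1CC3C(C)=CCS3(=O)=O | intermediate
13 | (1S,4aS,5R,8aS)‑1,4a‑dimethyl‑6‑methylidene‑5‑[(3‑methyl‑1,1‑dioxo‑2,5‑dihydrothiophen‑2‑yl)methyl]decahydronaphthalene‑1‑carboxylic acid | C=C1CC[C@H]2[C@@](C)(CCC[C@]2(C)C(=O)O)[C@@H]1CC3C(C)=CCS3(=O)=O | intermediate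
14 | 3‑methoxy‑2‑methylphenol | COc1cccc(O)c1C | starting material
15 | 2‑methoxy‑3‑methylcyclohexa‑2,5‑diene‑1,4‑dione | COC1=C(C)C(=O)C=CC1=O | intermediate
16 | (1S,4aS,5R,8aS)‑1,4a‑dimethyl‑6‑methylidene‑5‑[(2E)‑3‑methylpenta‑2,4‑dien‑1‑yl]decahydronaphthalene‑1‑carboxylic acid (formed in situ) | C=C1CC[C@H]2[C@@](C)(CCC[C@]2(C)C(=O)O)[C@@H]1C/C=C(C)/C=C | intermediate
17 | (1S,4aS,5R,8aS)‑5‑[(7‑methoxy‑2,6‑dimethyl‑5,8‑dioxo‑1,4,4a,5,8,8a‑hexahydronaphthalen‑1‑yl)methyl]‑1,4a‑dimethyl‑6‑methylidenedecahydronaphthalene‑1‑carboxylic acid (cis‑fused cycloadduct, isomer mixture at its three new centres, formed in situ) | C=C1CC[C@H]2[C@@](C)(CCC[C@]2(C)C(=O)O)[C@@H]1CC3C(C)=CCC4C3C(=O)C(OC)=C(C)C4=O | intermediate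
18 | (1S,4aS,5R,8aS)‑5‑[(7‑methoxy‑2,6‑dimethyl‑5,8‑dioxo‑5,8‑dihydronaphthalen‑1‑yl)methyl]‑1,4a‑dimethyl‑6‑methylidenedecahydronaphthalene‑1‑carboxylic acid | C=C1CC[C@H]2[C@@](C)(CCC[C@]2(C)C(=O)O)[C@@H]1Cc1c(C)ccc2c1C(=O)C(OC)=C(C)C2=O | intermediate
19 | (1S,4aS,5R,8aS)‑5‑[(7‑hydroxy‑2,6‑dimethyl‑5,8‑dioxo‑5,8‑dihydronaphthalen‑1‑yl)methyl]‑1,4a‑dimethyl‑6‑methylidenedecahydronaphthalene‑1‑carboxylic acid | C=C1CC[C@H]2[C@@](C)(CCC[C@]2(C)C(=O)O)[C@@H]1Cc1c(C)ccc2c1C(=O)C(O)=C(C)C2=O | target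

**Totals**
Total step count: 9. Longest linear sequence: 8 (steps 1–6, 8 and 9).

**Steps most likely to fail**

Step 2 (the proposed one‑flask hydroxylation/epoxidation; the selenium and titanium catalysts may poison each other, or site selectivity among the three trisubstituted alkenes may be poor). The fallback sets out from 3 and comes back at 5 using known chemistry only. SeO2 (0.5 equiv)/tBuOOH with salicylic acid in CH2Cl2 at rt gives a mixture of allylic alcohol 4 and the over‑oxidised (2E,6E,10E)‑12‑oxo enal F1. NaBH4/CeCl3 in MeOH returns the enal to 4, which is now isolated. A separate Katsuki–Sharpless epoxidation (Ti(OiPr)4, D‑(−)‑diethyl tartrate, tBuOOH, 4 Å MS, CH2Cl2, −20 °C) then gives 5.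

Step 3 (the radical at C‑1 is planar, so the CH2O/CH3 orientation rests only on a steric preference and the C‑1 epimer may form in quantity). The fallback sets out from 5 and comes back at 8, replacing the radical manifold by a cationic, stereospecific one. The primary alcohol is protected as the tert‑butyldimethylsilyl ether F2 (TBSCl, imidazole). MeAlCl2 in CH2Cl2 at −78 °C then triggers an epoxide‑opening cation–olefin bicyclisation in which anti‑periplanar π‑participation transfers the (E)‑geometry to C‑1 with full fidelity (CH2O equatorial). The price is proton‑loss regiochemistry: the exocyclic‑alkene product, the cyclised silyl ether F3, must be separated from endocyclic alkene isomers on AgNO3‑impregnated silica. HF·pyridine then gives 8.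

Step 8 (regiochemistry of the cycloaddition; the 2‑methyl group of the diene opposes the 1‑alkyl group, and the two quinone carbonyls may not differ enough). The fallback sets out from 13 and comes back at 17, using a dienophile with a single activating carbonyl. Commercial 2,4‑dimethoxy‑3‑methylphenol is oxidised with PhI(OAc)2 in MeOH to the quinone monoketal F4. Heating 13 with the monoketal (toluene, 110–130 °C) gives the ketal cycloadduct F5, in which the nucleophilic diene terminus can only add β to the one free carbonyl. Dilute HCl/THF unmasks cycloadduct 17, which is dehydrogenated with 15 (or MnO2) to 18 as in step 8.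

**Further compounds**
F1 | step 2 | 2‑[(2E,6E,10E)‑3,7,11‑trimethyl‑12‑oxododeca‑2,6,10‑trien‑1‑yl]‑3‑methyl‑2,5‑dihydrothiophene 1,1‑dioxide | O=C/C(C)=C/CC/C(C)=C/CC/C(C)=C/CC1C(C)=CCS1(=O)=O
F2 | step 3 | tert‑butyldimethylsilyl ether of 5 at the primary hydroxyl | CC(C)(C)[Si](C)(C)OC[C@@]1(C)O[C@@H]1CC/C(C)=C/CC/C(C)=C/CC2C(C)=CCS2(=O)=O
F3 | step 3 | (1S,2R,4aS,5R,8aS)‑1‑[(tert‑butyldimethylsilyloxy)methyl]‑1,4a‑dimethyl‑6‑methylidene‑5‑[(3‑methyl‑1,1‑dioxo‑2,5‑dihydrothiophen‑2‑yl)methyl]decahydronaphthalen‑2‑ol | C=C1CC[C@H]2[C@@](C)(CC[C@@H](O)[C@]2(C)CO[Si](C)(C)C(C)(C)C)[C@@H]1CC3C(C)=CCS3(=O)=O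
F4 | step 8 | 2,4,4‑trimethoxy‑3‑methylcyclohexa‑2,5‑dien‑1‑one | O=C1C=CC(OC)(OC)C(C)=C1OC
F5 | step 8 | (1S,4aS,5R,8aS)‑1,4a‑dimethyl‑6‑methylidene‑5‑[(5,5,7‑trimethoxy‑2,6‑dimethyl‑8‑oxo‑1,4,4a,5,8,8a‑hexahydronaphthalen‑1‑yl)methyl]decahydronaphthalene‑1‑carboxylic acid | C=C1CC[C@H]2[C@@](C)(CCC[C@]2(C)C(=O)O)[C@@H]1CC3C(C)=CCC4C3C(=O)C(OC)=C(C)C4(OC)OC
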